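The route rests on the C4–C4a bond. The key step is a Fries-type ring contraction: a seven-membered aryl lactone (O1–C2–C3–C4(=O)–O8–C8–C8a) rearranges with AlCl3 so that the acyl carbon C4 moves from O8 to C4a. This closes the pyranone ring (O1, C2, C3, C4, C4a, C8a), frees the 8-OH and cleaves both isopropyl ethers in one operation. It exploits the ortho relation of O1 (on C8a) and the C8 hydroxyl in ring A, which fixes the 5,7,8-pattern. The lactone comes from Baeyer–Villiger oxidation of an (S)-5,7-dialkoxyflavanone made by asymmetric arylation of a chromone; C2 is set there and carried through.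

Key step: step 6

Remark: the flavanone locants of the target (O1, C2, C3, C4, C4a, C5–C8, C8a; ring B primed) are used for the corresponding atoms of all intermediates.
Assumption: in step 3 the (S)-configured MeO-F12-BIPHEP is taken to deliver the 2S adduct; if the sense of induction is the opposite, its enantiomer is used.

Step 1
Reactants: 1 5,7-dihydroxy-4H-chromen-4-one
Product: 2 5,7-di(propan-2-yloxy)-4H-chromen-4-one
Conditions: 2-bromopropane (5 equiv), K2CO3 (4 equiv), DMF, 70 °C
Reagents that add atoms: 2-bromopropane CC(C)Br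
Why: Williamson ether synthesis: both phenoxides, the hydrogen-bonded 5-OH included, should be alkylated by an excess of the secondary bromide in warm DMF, while the chromone ring is inert to carbonate.

Step 2
Reactants: 3 2-bromo-4-iodophenol
Product: 6 (3-bromo-4-hydroxyphenyl)boronic acid, via aryl Grignard reagent 4 (not isolated), via dimethyl arylboronate 5 (not isolated)
Conditions: MeMgCl (1.0 equiv), LiCl, THF, −20 °C; i-PrMgCl·LiCl (1.1 equiv), −20 → 0 °C; B(OMe)3, −78 °C → rt; 1 M HCl
Reagents that add atoms: trimethyl borate COB(OC)OC; water O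
Why: After deprotonation of the phenol, iodine–magnesium exchange should take place at C–I much faster than at C–Br, and borylation of the aryl Grignard reagent followed by acidic hydrolysis gives the boronic acid.

Step 3
Reactants: 2 5,7-di(propan-2-yloxy)-4H-chromen-4-one; 6 (3-bromo-4-hydroxyphenyl)boronic acid
Product: 7 (2S)-2-(3-bromo-4-hydroxyphenyl)-5,7-di(propan-2-yloxy)-2,3-dihydro-4H-chromen-4-one
Conditions: [Rh(OH)(cod)]2 (1.5 mol %), (S)-MeO-F12-BIPHEP (3.3 mol %), 6 (2.5 equiv), CH2Cl2/H2O, rt
Reagents that add atoms: none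
Why: Rhodium-catalysed asymmetric 1,4-addition of an arylboronic acid to a chromone (Hayashi–Miyaura reaction): the chiral bisphosphine fixes the face of the C2=C3 bond that inserts into the aryl–rhodium bond and thereby sets C2 as S, and the aryl bromide and the free phenol are tolerated.

Step 4
Reactants: 7 (2S)-2-(3-bromo-4-hydroxyphenyl)-5,7-di(propan-2-yloxy)-2,3-dihydro-4H-chromen-4-one
Product: 8 2-bromo-4-[(2S)-4-oxo-5,7-di(propan-2-yloxy)-3,4-dihydro-2H-chromen-2-yl]phenyl acetate
Conditions: Ac2O (1.2 equiv), pyridine, DMAP (cat.), CH2Cl2, 0 °C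
Reagents that add atoms: acetic anhydride CC(=O)OC(C)=O
Why: O-Acetylation of the phenol under nucleophilic catalysis; the acetate turns the para oxygen of ring B from a strong donor into a weak one so that the benzylic C2–O1 bond will resist ionisation in step 6.

Step 5
Reactants: 8 2-bromo-4-[(2S)-4-oxo-5,7-di(propan-2-yloxy)-3,4-dihydro-2H-chromen-2-yl]phenyl acetate
Product: 9 2-bromo-4-[(4S)-2-oxo-7,9-di(propan-2-yloxy)-3,4-dihydro-2H-1,5-benzodioxepin-4-yl]phenyl acetate
Conditions: mCPBA (1.5 equiv), NaHCO3, CH2Cl2, 0 °C → rt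
Reagents that add atoms: mCPBA O=C(OO)c1cccc(Cl)c1
Why: Baeyer–Villiger oxidation: in the Criegee adduct the electron-rich 2,4,6-trioxygenated aryl carbon migrates in preference to C3H2, so that oxygen is inserted between C4 and the arene and the chromanone ring expands to the seven-membered aryl lactone without touching C2.

Step 6
Reactants: 9 2-bromo-4-[(4S)-2-oxo-7,9-di(propan-2-yloxy)-3,4-dihydro-2H-1,5-benzodioxepin-4-yl]phenyl acetate
Product: 11 2-bromo-4-[(2S)-5,7,8-trihydroxy-4-oxo-3,4-dihydro-2H-chromen-2-yl]phenyl acetate, via 8-hydroxychromanone diisopropyl ether 10 (not isolated)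
Conditions: AlCl3 (6 equiv), CH2Cl2 (0.02 M), −20 °C → rt, Ar; then ice-cold 1 M HCl
Reagents that add atoms: none
Why: AlCl3 binds the lactone carbonyl and breaks the acyl–O8 bond to give an aluminium phenoxide at O8 and an acylium ion (or acyl chloride–AlCl3 complex) that stays tied to C8a through C3–C2–O1; this electrophile attacks C4a, the free carbon ortho to O1, and rearomatisation gives chromanone 10, whose isopropyl ethers AlCl3 is expected to cleave as 2-chloropropane on warming. The closest known reaction type is the Lewis-acid Fries rearrangement of benzo-fused aryl lactones with ring contraction (dihydrocoumarin to 4-hydroxyindan-1-one), which likewise delivers the acyl group to a carbon meta to the ester oxygen by a dissociative path, since a direct transfer from O8 to C4a is geometrically impossible. The pyranone ring closes by 6-exo attack of the arene carbon C4a on the acylium carbon, so that the seven-membered ring O1–C2–C3–C4–O8–C8–C8a contracts to the six-membered ring O1–C2–C3–C4–C4a–C8a. No stereocentre is formed; C2 should keep its S configuration because no bond to it is broken, provided that the benzylic C2–O1 bond does not ionise and the aryloxide is not lost by β-elimination, and the acetoxy and bromo substituents of ring B are there to destabilise that benzylic cation. Regioselectivity is secured by the tether: from O1 only C4a can be reached (C8 carries O8, C6 is out of reach), C4a is activated by O1, O5 and O7, and high dilution disfavours intermolecular acylation at C6.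

Step 7
Reactants: 12 4-bromo-2-methylbut-1-ene
Product: 13 (3-methylbut-3-en-1-yl)zinc bromide
Conditions: Zn dust (1.5 equiv; activated with 1,2-dibromoethane and TMSCl), LiCl, THF, 25–40 °C; used as a titrated solution
Reagents that add atoms: zinc [Zn]
Why: Direct insertion of LiCl-activated zinc into the primary C–Br bond; the 1,1-disubstituted alkene is inert and a homoallylic zinc reagent does not rearrange.

Step 8
Reactants: 11 2-bromo-4-[(2S)-5,7,8-trihydroxy-4-oxo-3,4-dihydro-2H-chromen-2-yl]phenyl acetate; 13 (3-methylbut-3-en-1-yl)zinc bromide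
Product: 14 2-(3-methylbut-3-en-1-yl)-4-[(2S)-5,7,8-trihydroxy-4-oxo-3,4-dihydro-2H-chromen-2-yl]phenyl acetate
Conditions: Pd(OAc)2 (4 mol %), SPhos (8 mol %), 13 (5 equiv, slow addition), THF, 25 °C, Ar; then aq. NH4Cl
Reagents that add atoms: none
Why: Negishi sp2–sp3 cross-coupling: oxidative addition into the aryl bromide, transmetalation from the alkylzinc and reductive elimination promoted by the bulky biarylphosphine, which should outrun β-hydride elimination; the phenols are tolerated as zinc phenoxides when the zinc reagent is added slowly in excess, and ketone and aryl acetate do not react with RZnBr.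

Step 9
Reactants: 14 2-(3-methylbut-3-en-1-yl)-4-[(2S)-5,7,8-trihydroxy-4-oxo-3,4-dihydro-2H-chromen-2-yl]phenyl acetate
Product: 15 (2S)-5,7,8-trihydroxy-2-[4-hydroxy-3-(3-methylbut-3-en-1-yl)phenyl]-2,3-dihydro-4H-chromen-4-one
Conditions: NH4OAc (10 equiv), degassed MeOH/H2O (4:1), rt, Ar
Reagents that add atoms: none
Why: Ammonium acetate-mediated methanolysis of an aryl acetate at neutral pH, which should avoid both base-induced retro-oxa-Michael opening of the flavanone (loss of the C2 configuration, Wessely–Moser isomerisation) and acid-induced addition of the ortho phenol to the alkene.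

Compound list
1 | 5,7-dihydroxy-4H-chromen-4-one | O=c1ccoc2cc(O)cc(O)c12 | starting material
2 | 5,7-di(propan-2-yloxy)-4H-chromen-4-one | O=c1ccoc2cc(OC(C)C)cc(OC(C)C)c12 | intermediate
3 | 2-bromo-4-iodophenol | Oc1ccc(I)cc1Br | starting material
4 | chloromagnesium 2-bromo-4-(chloromagnesio)phenoxide (aryl Grignard reagent) | Cl[Mg]Oc1ccc([Mg]Cl)cc1Br | intermediate (not isolated)
5 | chloromagnesium 2-bromo-4-(dimethoxyboranyl)phenoxide (dimethyl arylboronate) | COB(OC)c1ccc(O[Mg]Cl)c(Br)c1 | intermediate (not isolated)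
6 | (3-bromo-4-hydroxyphenyl)boronic acid | OB(O)c1ccc(O)c(Br)c1 | intermediate
7 | (2S)-2-(3-bromo-4-hydroxyphenyl)-5,7-di(propan-2-yloxy)-2,3-dihydro-4H-chromen-4-one | Oc1ccc(cc1Br)[C@@H]2CC(=O)c3c(OC(C)C)cc(OC(C)C)cc3O2 | intermediate
8 | 2-bromo-4-[(2S)-4-oxo-5,7-di(propan-2-yloxy)-3,4-dihydro-2H-chromen-2-yl]phenyl acetate | CC(=O)Oc1ccc(cc1Br)[C@@H]2CC(=O)c3c(OC(C)C)cc(OC(C)C)cc3O2 | intermediate
9 | 2-bromo-4-[(4S)-2-oxo-7,9-di(propan-2-yloxy)-3,4-dihydro-2H-1,5-benzodioxepin-4-yl]phenyl acetate | CC(=O)Oc1ccc(cc1Br)[C@@H]2CC(=O)Oc3c(OC(C)C)cc(OC(C)C)cc3O2 | intermediate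
10 | 2-bromo-4-[(2S)-8-hydroxy-4-oxo-5,7-di(propan-2-yloxy)-3,4-dihydro-2H-chromen-2-yl]phenyl acetate (present as its aluminium phenoxide) | CC(=O)Oc1ccc(cc1Br)[C@@H]2CC(=O)c3c(OC(C)C)cc(OC(C)C)c(O)c3O2 | intermediate (not isolated)
11 | 2-bromo-4-[(2S)-5,7,8-trihydroxy-4-oxo-3,4-dihydro-2H-chromen-2-yl]phenyl acetate | CC(=O)Oc1ccc(cc1Br)[C@@H]2CC(=O)c3c(O)cc(O)c(O)c3O2 | intermediate
12 | 4-bromo-2-methylbut-1-ene | C=C(C)CCBr | starting material
13 | (3-methylbut-3-en-1-yl)zinc bromide | C=C(C)CC[Zn]Br | intermediate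
14 | 2-(3-methylbut-3-en-1-yl)-4-[(2S)-5,7,8-trihydroxy-4-oxo-3,4-dihydro-2H-chromen-2-yl]phenyl acetate | CC(=O)Oc1ccc(cc1CCC(C)=C)[C@@H]2CC(=O)c3c(O)cc(O)c(O)c3O2 | intermediate
15 | (2S)-5,7,8-trihydroxy-2-[4-hydroxy-3-(3-methylbut-3-en-1-yl)phenyl]-2,3-dihydro-4H-chromen-4-one | C=C(C)CCc1cc([C@@H]2CC(=O)c3c(O)cc(O)c(O)c3O2)ccc1O | target

Total step count: 9. Longest linear sequence: 7 steps (steps 1, 3, 4, 5, 6, 8 and 9, from compound 1).

Steps most likely to fail

Step 6 (key step). The acylium ion may lose the aryloxide by β-elimination, or the benzylic C2–O1 bond may ionise; either process erodes the C2 configuration. The ring-B acetate may also be cleaved or transferred by AlCl3, intermolecular acylation at C6 may compete, and the ring may be isopropylated while the ethers are cleaved. The fallback sets out from 9 and returns at 15; it separates acyl activation, ring closure and ether cleavage into mild stages and closes the pyranone ring from the open-chain acid. LiOH (THF/H2O, 0 °C) opens the lactone and removes the acetate to give (3S)-3-(3-bromo-4-hydroxyphenyl)-3-[2-hydroxy-3,5-di(propan-2-yloxy)phenoxy]propanoic acid F1. Trifluoroacetic anhydride (CH2Cl2, 0 °C) converts F1 into the mixed anhydride (3S)-3-[3-bromo-4-(trifluoroacetoxy)phenyl]-3-[3,5-di(propan-2-yloxy)-2-(trifluoroacetoxy)phenoxy]propanoic trifluoroacetic anhydride F2, in which both phenols are acylated as well. F2 should cyclise at C4a by intramolecular Friedel–Crafts acylation to (2S)-2-[3-bromo-4-(trifluoroacetoxy)phenyl]-4-oxo-5,7-di(propan-2-yloxy)-3,4-dihydro-2H-chromen-8-yl trifluoroacetate F3. Buffered aqueous methanol removes the trifluoroacetyl groups to give (2S)-2-(3-bromo-4-hydroxyphenyl)-8-hydroxy-5,7-di(propan-2-yloxy)-2,3-dihydro-4H-chromen-4-one F4. BCl3 (CH2Cl2, −78 → 0 °C) cleaves the isopropyl ethers to (2S)-2-(3-bromo-4-hydroxyphenyl)-5,7,8-trihydroxy-2,3-dihydro-4H-chromen-4-one F5. Negishi coupling of F5 with 13 under the conditions of step 8, with one further equivalent of 13, gives 15.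

Step 8. Protonolysis of the alkylzinc by the three phenols may outrun transmetalation, the catecholate may sequester the catalyst, and β-hydride elimination may lead to reduction or alkene isomerisation. The fallback sets out from 11 and returns at 15; it removes all acidic protons before the coupling. Ac2O/pyridine/DMAP (CH2Cl2, 0 °C) gives (2S)-2-(4-acetoxy-3-bromophenyl)-4-oxo-3,4-dihydro-2H-chromene-5,7,8-triyl triacetate F6. Negishi coupling with 13 (1.5 equiv, Pd(OAc)2/SPhos, THF, rt) gives (2S)-2-[4-acetoxy-3-(3-methylbut-3-en-1-yl)phenyl]-4-oxo-3,4-dihydro-2H-chromene-5,7,8-triyl triacetate F7. NH4OAc in aqueous methanol, as in step 9 with a longer reaction time, removes all four acetates to give 15.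

Step 3. Protodeboronation of the electron-rich free-phenol boronic acid, slow insertion of the electron-rich, peri-substituted chromone, poor facial selectivity and a second addition to the product ketone are the likely problems. The fallback sets out from 3 and returns at 8, so that step 4 is no longer needed; the phenol is masked before the C–C bond is formed and a Pd(II) catalyst is used. Ac2O/pyridine gives 2-bromo-4-iodophenyl acetate F8. Miyaura borylation (B2pin2, PdCl2(dppf), KOAc, dioxane, 80 °C), selective for C–I, gives 2-bromo-4-(4,4,5,5-tetramethyl-1,3,2-dioxaborolan-2-yl)phenyl acetate F9. NaIO4/NH4OAc (acetone/H2O, rt) gives (4-acetoxy-3-bromophenyl)boronic acid F10. Pd(II)-catalysed asymmetric conjugate addition of F10 to 2 (Pd(OCOCF3)2, t-BuPyOx of the hand that gives 2S, NH4PF6, H2O, ClCH2CH2Cl, 60 °C) gives 8.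

Further compounds
F1 | step 6 | (3S)-3-(3-bromo-4-hydroxyphenyl)-3-[2-hydroxy-3,5-di(propan-2-yloxy)phenoxy]propanoic acid | Oc1ccc(cc1Br)[C@H](CC(O)=O)Oc2cc(OC(C)C)cc(OC(C)C)c2O
F2 | step 6 | (3S)-3-[3-bromo-4-(trifluoroacetoxy)phenyl]-3-[3,5-di(propan-2-yloxy)-2-(trifluoroacetoxy)phenoxy]propanoic trifluoroacetic anhydride | FC(F)(F)C(=O)Oc1ccc(cc1Br)[C@H](CC(=O)OC(=O)C(F)(F)F)Oc2cc(OC(C)C)cc(OC(C)C)c2OC(=O)C(F)(F)F
F3 | step 6 | (2S)-2-[3-bromo-4-(trifluoroacetoxy)phenyl]-4-oxo-5,7-di(propan-2-yloxy)-3,4-dihydro-2H-chromen-8-yl trifluoroacetate | FC(F)(F)C(=O)Oc1ccc(cc1Br)[C@@H]2CC(=O)c3c(OC(C)C)cc(OC(C)C)c(OC(=O)C(F)(F)F)c3O2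
F4 | step 6 | (2S)-2-(3-bromo-4-hydroxyphenyl)-8-hydroxy-5,7-di(propan-2-yloxy)-2,3-dihydro-4H-chromen-4-one | Oc1ccc(cc1Br)[C@@H]2CC(=O)c3c(OC(C)C)cc(OC(C)C)c(O)c3O2
F5 | step 6 | (2S)-2-(3-bromo-4-hydroxyphenyl)-5,7,8-trihydroxy-2,3-dihydro-4H-chromen-4-one | Oc1ccc(cc1Br)[C@@H]2CC(=O)c3c(O)cc(O)c(O)c3O2
F6 | step 8 | (2S)-2-(4-acetoxy-3-bromophenyl)-4-oxo-3,4-dihydro-2H-chromene-5,7,8-triyl triacetate | CC(=O)Oc1ccc(cc1Br)[C@@H]2CC(=O)c3c(OC(C)=O)cc(OC(C)=O)c(OC(C)=O)c3O2
F7 | step 8 | (2S)-2-[4-acetoxy-3-(3-methylbut-3-en-1-yl)phenyl]-4-oxo-3,4-dihydro-2H-chromene-5,7,8-triyl triacetate | CC(=O)Oc1ccc(cc1CCC(C)=C)[C@@H]2CC(=O)c3c(OC(C)=O)cc(OC(C)=O)c(OC(C)=O)c3O2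
F8 | step 3 | 2-bromo-4-iodophenyl acetate | CC(=O)Oc1ccc(I)cc1Br
F9 | step 3 | 2-bromo-4-(4,4,5,5-tetramethyl-1,3,2-dioxaborolan-2-yl)phenyl acetate | CC(=O)Oc1ccc(cc1Br)B2OC(C)(C)C(C)(C)O2
F10 | step 3 | (4-acetoxy-3-bromophenyl)boronic acid | CC(=O)Oc1ccc(cc1Br)B(O)O
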